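**Plan**
- Retrosynthetic cuts: first the two aryl O–Si bonds; then ring C at O1–C2 and C4–C4a in one event, which divides the target into ring A as a lithium 2-lithiophenoxide and ring B with C2–C3–C4 as a trans-glycidic morpholine amide; then the epoxide oxygen, the aryl–alkene bond (Heck) and the aryl–prenyl bonds.
- Enabling feature: ring C is bounded on ring A by the phenolic oxygen O1 and its ortho carbon C4a (a 1,3-O,C-dinucleophile) and on the three-carbon unit by the acyl carbon C4 and the benzylic carbon C2 (a 1,3-dielectrophile once C2–C3 is an epoxide). The electron-rich ring B on C2 and the unsubstituted C5 steer the closure 6-endo.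
- Forward order: fragment A (resorcinol bis-MOM ether → C8 prenyl → C4a iodide → mono-TIPS iodophenol, steps 1–4); fragment B (4-iodophenol → two prenyls → TBS ether → enamide → epoxide, steps 5–8); union of the fragments builds ring C (step 9); desilylation (step 10).
- Stereochemistry: C3 (R) comes from the catalytic asymmetric epoxidation and is carried through unchanged; C2 (R) arises by SN2 inversion at the benzylic epoxide carbon in the ring closure, hence 2,3-trans.

Key step: step 9

Assumption: the Sm–(S)-BINOL–Ph3As=O catalyst is taken to give the (2R,3S)-epoxy amide, by analogy with β-aryl enones and enamides; should the sense prove opposite, (R)-BINOL is used with no other change.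

**Step 1**
Reactants: 1 1,3-bis(methoxymethoxy)benzene
Product: 3 1,3-bis(methoxymethoxy)-2-(3-methylbut-2-en-1-yl)benzene, via the 2-lithio derivative 2 (not isolated)
Conditions: n-BuLi, THF, 0 °C to rt; CuI (10 mol %), prenyl bromide, −78 °C to rt
Reagents that add atoms: prenyl bromide (1-bromo-3-methylbut-2-ene), CC(C)=CCBr
Why: Directed ortho-metalation takes the C–H flanked by both OMOM groups, and the copper-catalysed alkylation of the aryllithium with prenyl bromide at its primary carbon is the standard entry to 2-prenylresorcinol ethers.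

**Step 2**
Reactants: 3 1,3-bis(methoxymethoxy)-2-(3-methylbut-2-en-1-yl)benzene
Product: 5 1-iodo-2,4-bis(methoxymethoxy)-3-(3-methylbut-2-en-1-yl)benzene, via the 4-lithio derivative 4 (not isolated)
Conditions: n-BuLi, TMEDA, THF, −78 to −20 °C; I2, THF, −78 °C to rt
Reagents that add atoms: iodine, II
Why: A second directed ortho-metalation at the only remaining position ortho to an OMOM group, under kinetic conditions that should favour ring lithiation over removal of a benzylic–allylic proton, followed by iodinolysis of the C–Li bond, places the halogen without exposing an ortho-prenylphenol to an electrophilic halogenating agent.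

**Step 3**
Reactants: 5 1-iodo-2,4-bis(methoxymethoxy)-3-(3-methylbut-2-en-1-yl)benzene
Product: 6 4-iodo-2-(3-methylbut-2-en-1-yl)benzene-1,3-diol
Conditions: HCl (cat.), MeOH, rt
Reagents that add atoms: none
Why: Acid-catalysed acetal exchange with methanol cleaves both MOM ethers, and room temperature should keep the ortho-prenylphenol from cyclising to a chroman.

**Step 4**
Reactants: 6 4-iodo-2-(3-methylbut-2-en-1-yl)benzene-1,3-diol
Product: 7 6-iodo-2-(3-methylbut-2-en-1-yl)-3-[(triisopropylsilyl)oxy]phenol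
Conditions: TIPSCl (1.05 equiv), imidazole, CH2Cl2, 0 °C
Reagents that add atoms: triisopropylsilyl chloride, CC(C)[Si](Cl)(C(C)C)C(C)C
Why: Regioselective silylation should occur at the hydroxyl para to iodine, because the other hydroxyl is flanked by iodine and the prenyl group, is more acidic and is hydrogen-bonded to iodine, so the bulky silyl chloride is kept away from it.

**Step 5**
Reactants: 8 4-iodophenol
Product: 9 4-iodo-2,6-bis(3-methylbut-2-en-1-yl)phenol
Conditions: prenyl bromide (2.5 equiv), aq. KOH, rt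
Reagents that add atoms: prenyl bromide (1-bromo-3-methylbut-2-ene), CC(C)=CCBr
Why: Ortho C-alkylation of a phenoxide in water, where the oxygen is hydrogen-bonded and the para position is blocked by iodine, is the precedented o,o'-diprenylation of 4-halophenols.

**Step 6**
Reactants: 9 4-iodo-2,6-bis(3-methylbut-2-en-1-yl)phenol
Product: 10 tert-butyl[4-iodo-2,6-bis(3-methylbut-2-en-1-yl)phenoxy]dimethylsilane
Conditions: TBSCl, imidazole, DMF, 40 °C
Reagents that add atoms: tert-butyldimethylsilyl chloride, CC(C)(C)[Si](C)(C)Cl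
Why: Standard silylation of a 2,6-dialkylphenol gives a hindered aryl silyl ether that should survive the Heck, epoxidation and organolithium steps.

**Step 7**
Reactants: 10 tert-butyl[4-iodo-2,6-bis(3-methylbut-2-en-1-yl)phenoxy]dimethylsilane; 11 4-acryloylmorpholine
Product: 12 (E)-3-[4-(tert-butyldimethylsilyloxy)-3,5-bis(3-methylbut-2-en-1-yl)phenyl]-1-(morpholin-4-yl)prop-2-en-1-one
Conditions: Pd(OAc)2 (5 mol %), P(o-tol)3 (10 mol %), Et3N, DMF, 90 °C
Reagents that add atoms: none
Why: The Mizoroki–Heck reaction of an unhindered aryl iodide with an acrylamide gives the E-enamide, and the trisubstituted prenyl alkenes are too hindered to take part.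

**Step 8**
Reactants: 12 (E)-3-[4-(tert-butyldimethylsilyloxy)-3,5-bis(3-methylbut-2-en-1-yl)phenyl]-1-(morpholin-4-yl)prop-2-en-1-one
Product: 13 {(2R,3S)-3-[4-(tert-butyldimethylsilyloxy)-3,5-bis(3-methylbut-2-en-1-yl)phenyl]oxiran-2-yl}(morpholin-4-yl)methanone
Conditions: Sm(O-i-Pr)3 (10 mol %), (S)-BINOL (10 mol %), Ph3As=O (10 mol %), t-BuOOH (decane), 4 Å MS, THF, rt
Reagents that add atoms: tert-butyl hydroperoxide, CC(C)(C)OO
Why: In this lanthanide–BINOL-catalysed nucleophilic epoxidation of an α,β-unsaturated morpholinyl amide (Weitz–Scheffer type), the metal-bound peroxide adds only to the electron-poor enamide, so the prenyl alkenes are untouched; the BINOL ligand selects the alkene face and sets both epoxide carbons, trans from the E alkene.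

**Step 9**
Reactants: 7 6-iodo-2-(3-methylbut-2-en-1-yl)-3-[(triisopropylsilyl)oxy]phenol; 13 {(2R,3S)-3-[4-(tert-butyldimethylsilyloxy)-3,5-bis(3-methylbut-2-en-1-yl)phenyl]oxiran-2-yl}(morpholin-4-yl)methanone
Product: 17 (2R,3R)-2-[4-(tert-butyldimethylsilyloxy)-3,5-bis(3-methylbut-2-en-1-yl)phenyl]-3-hydroxy-8-(3-methylbut-2-en-1-yl)-7-[(triisopropylsilyl)oxy]-2,3-dihydro-4H-chromen-4-one, via dianion 14 (not isolated), via tetrahedral adduct 15 (not isolated), via epoxy ketone phenoxide 16 (not isolated)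
Conditions: 7 (1.15 equiv), MeLi (1.0 equiv per 7), THF, −78 °C; t-BuLi (2.0 equiv per 7), −78 °C; 13 (1.0 equiv), −78 to −40 °C; MeOH, −40 °C to rt; AcOH
Reagents that add atoms: none
Why: Proposed new method: MeLi removes the phenolic proton and t-BuLi effects iodine–lithium exchange to give the lithium 2-lithiophenoxide 14, whose C–Li bond should add to the morpholine amide carbonyl of 13 faster than to the epoxide, giving the chelated tetrahedral adduct 15 (C4–C4a bond); methanol collapses 15 to the epoxy ketone phenoxide 16, whose phenoxide oxygen then opens the epoxide at the benzylic carbon (O1–C2 bond). The closest known reaction types are the acylation of aryllithiums by Weinreb or morpholine amides, glycidic ones included, and the base-mediated cyclisation of 2'-hydroxychalcone epoxides to dihydroflavonols (first stage of the Algar–Flynn–Oyamada sequence); what is new is their union as a one-flask (3+3) annulation of an unprotected ortho-metalated phenoxide with an enantiopure glycidic amide. Ring C closes by a 6-endo-tet epoxide opening, which should be preferred over 5-exo attack at the α-carbon (leading to a 2-(hydroxybenzyl)benzofuranone) because the attacked carbon is benzylic to the electron-rich ring B, lithium bridges the ketone and epoxide oxygens, and C5 of ring A carries no substituent. C3 keeps the configuration of the epoxide α-carbon, whose C–O bond is not broken, and C2 is formed with inversion at the (S)-configured benzylic epoxide carbon, so the trans epoxide should give the 2,3-trans (2R,3R) product. The step needs chemoselectivity (amide carbonyl over epoxide and over the prenyl benzylic protons, secured by −78 °C and the chelating morpholine amide), 6-endo regioselectivity and a stereospecific SN2 opening; the silyloxy group of ring B is twisted out of conjugation by its two ortho prenyl groups, which limits benzylic ionisation, and the trans isomer is in any case the more stable one.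

**Step 10**
Reactants: 17 (2R,3R)-2-[4-(tert-butyldimethylsilyloxy)-3,5-bis(3-methylbut-2-en-1-yl)phenyl]-3-hydroxy-8-(3-methylbut-2-en-1-yl)-7-[(triisopropylsilyl)oxy]-2,3-dihydro-4H-chromen-4-one
Product: 18 (2R,3R)-3,7-dihydroxy-2-[4-hydroxy-3,5-bis(3-methylbut-2-en-1-yl)phenyl]-8-(3-methylbut-2-en-1-yl)-2,3-dihydro-4H-chromen-4-one
Conditions: HF·pyridine, pyridine, THF, 0 °C to rt
Reagents that add atoms: none
Why: Fluoride cleavage of both aryl silyl ethers under mildly acidic buffered conditions should spare the prenyl groups and the α-ketol and avoid the base-induced ring opening that would epimerise C2.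

**Compound list**
1 | 1,3-bis(methoxymethoxy)benzene | COCOc1cccc(OCOC)c1 | starting material
2 | 2-lithio-1,3-bis(methoxymethoxy)benzene | COCOc1cccc(OCOC)c1[Li] | intermediate
3 | 1,3-bis(methoxymethoxy)-2-(3-methylbut-2-en-1-yl)benzene | COCOc1cccc(OCOC)c1CC=C(C)C | intermediate
4 | 4-lithio-1,3-bis(methoxymethoxy)-2-(3-methylbut-2-en-1-yl)benzene | COCOc1ccc([Li])c(OCOC)c1CC=C(C)C | intermediate
5 | 1-iodo-2,4-bis(methoxymethoxy)-3-(3-methylbut-2-en-1-yl)benzene | COCOc1ccc(I)c(OCOC)c1CC=C(C)C | intermediate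
6 | 4-iodo-2-(3-methylbut-2-en-1-yl)benzene-1,3-diol | Oc1ccc(I)c(O)c1CC=C(C)C | intermediate
7 | 6-iodo-2-(3-methylbut-2-en-1-yl)-3-[(triisopropylsilyl)oxy]phenol | CC(C)[Si](Oc1ccc(I)c(O)c1CC=C(C)C)(C(C)C)C(C)C | intermediate
8 | 4-iodophenol | Oc1ccc(I)cc1 | starting material
9 | 4-iodo-2,6-bis(3-methylbut-2-en-1-yl)phenol | CC(C)=CCc1cc(I)cc(CC=C(C)C)c1O | intermediate
10 | tert-butyl[4-iodo-2,6-bis(3-methylbut-2-en-1-yl)phenoxy]dimethylsilane | CC(C)=CCc1cc(I)cc(CC=C(C)C)c1O[Si](C)(C)C(C)(C)C | intermediate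
11 | 4-acryloylmorpholine | C=CC(=O)N1CCOCC1 | starting material
12 | (E)-3-[4-(tert-butyldimethylsilyloxy)-3,5-bis(3-methylbut-2-en-1-yl)phenyl]-1-(morpholin-4-yl)prop-2-en-1-one | CC(C)=CCc1cc(/C=C/C(=O)N2CCOCC2)cc(CC=C(C)C)c1O[Si](C)(C)C(C)(C)C | intermediate
13 | {(2R,3S)-3-[4-(tert-butyldimethylsilyloxy)-3,5-bis(3-methylbut-2-en-1-yl)phenyl]oxiran-2-yl}(morpholin-4-yl)methanone | O=C(N1CCOCC1)[C@@H]2O[C@H]2c3cc(CC=C(C)C)c(O[Si](C)(C)C(C)(C)C)c(CC=C(C)C)c3 | intermediate
14 | lithium 2-lithio-6-(3-methylbut-2-en-1-yl)-5-[(triisopropylsilyl)oxy]phenoxide (dianion) | CC(C)[Si](Oc1ccc([Li])c(O[Li])c1CC=C(C)C)(C(C)C)C(C)C | intermediate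
15 | dilithium tetrahedral adduct of 14 with the amide carbonyl of 13 (aminal carbon unassigned) | CC(C)[Si](Oc1ccc(C(O[Li])(N2CCOCC2)[C@@H]3O[C@H]3c4cc(CC=C(C)C)c(O[Si](C)(C)C(C)(C)C)c(CC=C(C)C)c4)c(O[Li])c1CC=C(C)C)(C(C)C)C(C)C | intermediate
16 | lithium phenoxide of {(2R,3S)-3-[4-(tert-butyldimethylsilyloxy)-3,5-bis(3-methylbut-2-en-1-yl)phenyl]oxiran-2-yl}{2-hydroxy-3-(3-methylbut-2-en-1-yl)-4-[(triisopropylsilyl)oxy]phenyl}methanone | CC(C)[Si](Oc1ccc(C(=O)[C@@H]2O[C@H]2c3cc(CC=C(C)C)c(O[Si](C)(C)C(C)(C)C)c(CC=C(C)C)c3)c(O[Li])c1CC=C(C)C)(C(C)C)C(C)C | intermediate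
17 | (2R,3R)-2-[4-(tert-butyldimethylsilyloxy)-3,5-bis(3-methylbut-2-en-1-yl)phenyl]-3-hydroxy-8-(3-methylbut-2-en-1-yl)-7-[(triisopropylsilyl)oxy]-2,3-dihydro-4H-chromen-4-one | CC(C)=CCc1cc([C@H]2Oc3c(ccc(O[Si](C(C)C)(C(C)C)C(C)C)c3CC=C(C)C)C(=O)[C@@H]2O)cc(CC=C(C)C)c1O[Si](C)(C)C(C)(C)C | intermediate
18 | (2R,3R)-3,7-dihydroxy-2-[4-hydroxy-3,5-bis(3-methylbut-2-en-1-yl)phenyl]-8-(3-methylbut-2-en-1-yl)-2,3-dihydro-4H-chromen-4-one | CC(C)=CCc1cc([C@H]2Oc3c(ccc(O)c3CC=C(C)C)C(=O)[C@@H]2O)cc(CC=C(C)C)c1O | target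

**Step count**
Total steps: 10. Longest linear sequence: 6 (steps 1–4, 9, 10 or steps 5–8, 9, 10).

**Steps most likely to fail**

Step 9 (proposed new method). The aryllithium may attack the epoxide or be quenched by proton transfer instead of adding to the amide; the phenoxide may open the epoxide 5-exo; or benzylic ionisation may erode the stereospecificity at C2. The fallback sets out from 7 and 13 and comes back at 17, using known reactions one at a time. Compound 7 is O-allylated (allyl bromide, K2CO3, acetone) to 2-(allyloxy)-1-iodo-3-(3-methylbut-2-en-1-yl)-4-[(triisopropylsilyl)oxy]benzene F1. Iodine–lithium exchange (t-BuLi, THF, −78 °C), addition to 13 and an AcOH quench at −78 °C should give the isolated O-allyl epoxy ketone F2, an ordinary aryllithium acylation by a morpholine amide. Pd(PPh3)4 with morpholine as allyl acceptor then frees the 2-hydroxyaryl epoxy ketone F3, which is closed with NaOAc in EtOH, the known cyclisation of 2'-hydroxychalcone epoxides, to 17.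

Step 8. Conjugate addition of the peroxide to a hindered, electron-rich enamide may be slow, and enantioselectivity or the aryl silyl ether may suffer on long exposure to the basic catalyst. The fallback sets out from 10 and comes back at 13, with reagent-controlled stereochemistry of predictable sense. A Mizoroki–Heck reaction of 10 with methyl acrylate gives the methyl cinnamate F4. DIBAL-H reduction gives the allylic alcohol F5. Sharpless asymmetric epoxidation (Ti(O-i-Pr)4, L-(+)-diethyl tartrate, t-BuOOH, 4 Å MS, CH2Cl2, −20 °C), which leaves the non-allylic prenyl alkenes alone, gives the (2S,3S)-epoxy alcohol F6. Buffered TEMPO/PhI(OAc)2 oxidation gives the (2R,3S)-glycidic acid F7, which is coupled at once with morpholine (EDC, HOBt) to give 13.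

Step 5. O-alkylation and over-alkylation to dienones may compete with the twofold ortho C-alkylation and leave a poor mass balance. The fallback sets out from 8 and comes back at 12, placing both prenyl groups by cross-coupling. Compound 8 is brominated at both ortho positions (NBS, MeCN) to 2,6-dibromo-4-iodophenol F8. A Mizoroki–Heck reaction with 11, selective for the C–I bond, gives the dibromo enamide F9. A twofold Stille coupling with tributyl(3-methylbut-2-en-1-yl)stannane (Pd(PPh3)4, DMF, 100 °C) gives the diprenyl phenol F10, and silylation (TBSCl, imidazole, DMF) gives 12.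

**Further compounds**
F1 | step 9 | 2-(allyloxy)-1-iodo-3-(3-methylbut-2-en-1-yl)-4-[(triisopropylsilyl)oxy]benzene | C=CCOc1c(I)ccc(O[Si](C(C)C)(C(C)C)C(C)C)c1CC=C(C)C
F2 | step 9 | {(2R,3S)-3-[4-(tert-butyldimethylsilyloxy)-3,5-bis(3-methylbut-2-en-1-yl)phenyl]oxiran-2-yl}{2-(allyloxy)-3-(3-methylbut-2-en-1-yl)-4-[(triisopropylsilyl)oxy]phenyl}methanone | C=CCOc1c(C(=O)[C@@H]2O[C@H]2c3cc(CC=C(C)C)c(O[Si](C)(C)C(C)(C)C)c(CC=C(C)C)c3)ccc(O[Si](C(C)C)(C(C)C)C(C)C)c1CC=C(C)C
F3 | step 9 | {(2R,3S)-3-[4-(tert-butyldimethylsilyloxy)-3,5-bis(3-methylbut-2-en-1-yl)phenyl]oxiran-2-yl}{2-hydroxy-3-(3-methylbut-2-en-1-yl)-4-[(triisopropylsilyl)oxy]phenyl}methanone | Oc1c(C(=O)[C@@H]2O[C@H]2c3cc(CC=C(C)C)c(O[Si](C)(C)C(C)(C)C)c(CC=C(C)C)c3)ccc(O[Si](C(C)C)(C(C)C)C(C)C)c1CC=C(C)C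
F4 | step 8 | methyl (E)-3-[4-(tert-butyldimethylsilyloxy)-3,5-bis(3-methylbut-2-en-1-yl)phenyl]prop-2-enoate | COC(=O)/C=C/c1cc(CC=C(C)C)c(O[Si](C)(C)C(C)(C)C)c(CC=C(C)C)c1
F5 | step 8 | (E)-3-[4-(tert-butyldimethylsilyloxy)-3,5-bis(3-methylbut-2-en-1-yl)phenyl]prop-2-en-1-ol | OC/C=C/c1cc(CC=C(C)C)c(O[Si](C)(C)C(C)(C)C)c(CC=C(C)C)c1
F6 | step 8 | {(2S,3S)-3-[4-(tert-butyldimethylsilyloxy)-3,5-bis(3-methylbut-2-en-1-yl)phenyl]oxiran-2-yl}methanol | OC[C@@H]1O[C@H]1c2cc(CC=C(C)C)c(O[Si](C)(C)C(C)(C)C)c(CC=C(C)C)c2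
F7 | step 8 | (2R,3S)-3-[4-(tert-butyldimethylsilyloxy)-3,5-bis(3-methylbut-2-en-1-yl)phenyl]oxirane-2-carboxylic acid | OC(=O)[C@@H]1O[C@H]1c2cc(CC=C(C)C)c(O[Si](C)(C)C(C)(C)C)c(CC=C(C)C)c2
F8 | step 5 | 2,6-dibromo-4-iodophenol | Oc1c(Br)cc(I)cc1Br
F9 | step 5 | (E)-3-(3,5-dibromo-4-hydroxyphenyl)-1-(morpholin-4-yl)prop-2-en-1-one | O=C(/C=C/c1cc(Br)c(O)c(Br)c1)N2CCOCC2
F10 | step 5 | (E)-3-[4-hydroxy-3,5-bis(3-methylbut-2-en-1-yl)phenyl]-1-(morpholin-4-yl)prop-2-en-1-one | CC(C)=CCc1cc(/C=C/C(=O)N2CCOCC2)cc(CC=C(C)C)c1O
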